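The 1,2-dioxane is numbered O1, O2, C3 (methyl, 2-carboxyethyl), C4, C5, C6 (methyl, 8-phenyloctyl). C3 is a tertiary peroxy carbon flanked by the ring CH2 C4, the pattern left by Markovnikov carbo-peroxidation of a 1,1-disubstituted alkene, so the ring is cut at C4–C5 and O2–C3. In the key step an enantiopure α-silylperoxy aldehyde, which already holds C6, C5 and both oxygens, is attacked at its carbonyl carbon by ethyl 4-methylpent-4-enoate inside a chiral silylium–IDPi ion pair, and the peroxide closes onto the tertiary cation. The C5 hydroxyl left by this polar (4+2) annulation is removed by dehydration and diimide reduction; C6 derives from (S)-2-methylglycidol.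

Key step: step 6

Remark: the carbon that becomes C3 is written 3S in 11–13 and 3R in 14 and 15 only because the CIP ranks of its neighbours change; its spatial arrangement is the same throughout.
Assumption: (7-bromoheptyl)benzene, (S)-2-methylglycidol and ethyl 4-methylpent-4-enoate are taken as purchasable; anhydrous ethereal H2O2 is prepared in the usual way.

Step 1
Reactants: 1 (7-bromoheptyl)benzene; 2 (S)-2-methylglycidol
Product: 4 (R)-2-methyl-10-phenyldecane-1,2-diol, via 7-phenylheptylmagnesium bromide 3 (not isolated)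
Conditions: Mg, THF, reflux; then CuI (10 mol%), 2 (0.45 equiv relative to 3), THF, −30 → 0 °C; aq NH4Cl work-up
Reagents that add atoms: none
Why: Copper-catalysed Grignard opening of the epoxide is an SN2 attack at the unhindered CH2 and leaves the quaternary carbinol centre of 2 untouched (Payne rearrangement of the alkoxide is degenerate and cannot erode ee), so the diol should form as the R isomer.

Step 2
Reactants: 4 (R)-2-methyl-10-phenyldecane-1,2-diol
Product: 6 (R)-2-methyl-2-(8-phenyloctyl)oxirane, via primary monotosylate 5 (not isolated)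
Conditions: TsCl, pyridine, CH2Cl2, 0 °C; then K2CO3, MeOH, rt
Reagents that add atoms: none
Why: Selective tosylation of the primary hydroxyl and Williamson closure by the tertiary alkoxide (3-exo-tet) should give the epoxide without touching the stereocentre.

Step 3
Reactants: 6 (R)-2-methyl-2-(8-phenyloctyl)oxirane
Product: 7 (S)-2-hydroperoxy-2-methyl-10-phenyldecan-1-ol
Conditions: H2O2 (anhydrous, in Et2O, 10 equiv), H3PMo12O40 (3 mol%), Et2O, 0 °C → rt
Reagents that add atoms: hydrogen peroxide, OO
Why: Acid-catalysed perhydrolysis of a 2,2-disubstituted epoxide delivers H2O2 to the tertiary carbon with inversion (borderline SN2), which should convert the R epoxide into the S tertiary hydroperoxide that becomes C6.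

Step 4
Reactants: 7 (S)-2-hydroperoxy-2-methyl-10-phenyldecan-1-ol
Product: 8 (S)-2-methyl-10-phenyl-2-[(triethylsilyl)peroxy]decan-1-ol
Conditions: Et3SiCl (1.05 equiv), imidazole, DMF, −40 → −20 °C
Reagents that add atoms: chlorotriethylsilane, CC[Si](Cl)(CC)CC
Why: Silylation of a hydroperoxide should be chemoselective because the O–O–H group is markedly more acidic than the neopentyl-type primary alcohol and is an α-effect nucleophile.

Step 5
Reactants: 8 (S)-2-methyl-10-phenyl-2-[(triethylsilyl)peroxy]decan-1-ol
Product: 9 (S)-2-methyl-10-phenyl-2-[(triethylsilyl)peroxy]decanal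
Conditions: Dess–Martin periodinane, NaHCO3, CH2Cl2, 0 °C → rt
Reagents that add atoms: none
Why: Dess–Martin oxidation of a primary alcohol under buffered conditions should give the aldehyde, whose quaternary α-carbon cannot epimerise.

Step 6
Reactants: 9 (S)-2-methyl-10-phenyl-2-[(triethylsilyl)peroxy]decanal; 10 ethyl 4-methylpent-4-enoate
Product: 12 ethyl 3-[(3S,6S)-5-hydroxy-3,6-dimethyl-6-(8-phenyloctyl)-1,2-dioxan-3-yl]propanoate, via C5 triethylsilyl ether 11 (not isolated)
Conditions: 10 (3 equiv), one enantiomer of a confined chiral imidodiphosphorimidate Brønsted acid (IDPi, 5 mol%), allylSiEt3 (10 mol%, silylium initiator), toluene, −60 °C; then HF·pyridine, THF, 0 °C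
Reagents that add atoms: none
Why: Proposed new method: Et3Si+ held by the confined chiral IDPi anion binds the aldehyde oxygen of 9, the CH2 terminus of 10 adds to the carbonyl carbon (C5–C4 bond) and the tertiary cation at C3 is captured by the silylated distal peroxide oxygen (O2–C3 bond), the silylperoxonium ion then returning Et3Si+ to the anion so that the cycle turns over and 11 carries the silyl group on the C5 oxygen. The closest known reaction types are the Lewis-acid (3+2) annulation of silyl peroxyketals with alkenes that gives 1,2-dioxolanes, of which this is the one-carbon-longer version with an activated aldehyde in place of the peroxycarbenium ion, and the IDPi-catalysed asymmetric intermolecular Prins reaction that gives 1,3-dioxanes. The 1,2-dioxane ring closes in a stepwise polar (4+2) annulation, the last event being attack of oxygen on the trigonal cationic carbon through a six-membered chair transition state. C3 is set by catalyst control: the resident C6 centre (methyl against CH2) gives no useful bias, so the anion, of a type known to discriminate the faces of aliphatic tertiary cations in hydroalkoxylation, must do so, and the catalyst enantiomer that gives 3S is chosen in the first runs, while the C5 carbinol centre may form as either epimer because steps 7 and 8 erase it. The step needs Markovnikov regiochemistry, secured by the 1,1-disubstitution of 10 (CH2 attacks, tertiary cation forms), and capture by the peroxide in preference to proton loss, which is tolerated because ene isomers are re-protonated by the free acid back to the same ion pair while the ethyl ester can cap the cation only reversibly.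

Step 7
Reactants: 12 ethyl 3-[(3S,6S)-5-hydroxy-3,6-dimethyl-6-(8-phenyloctyl)-1,2-dioxan-3-yl]propanoate
Product: 13 ethyl 3-[(3S,6S)-3,6-dimethyl-6-(8-phenyloctyl)-3,6-dihydro-1,2-dioxin-3-yl]propanoate
Conditions: Burgess reagent, toluene, 60 °C
Reagents that add atoms: none
Why: Burgess dehydration (thermal syn-elimination of the sulfamate ester) can only remove a C4 hydrogen because C6 is quaternary, so either C5 epimer should give the ring alkene while the di-tertiary peroxide, which has no α-hydrogen, stays intact.

Step 8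
Reactants: 13 ethyl 3-[(3S,6S)-3,6-dimethyl-6-(8-phenyloctyl)-3,6-dihydro-1,2-dioxin-3-yl]propanoate
Product: 14 ethyl 3-[(3R,6S)-3,6-dimethyl-6-(8-phenyloctyl)-1,2-dioxan-3-yl]propanoate
Conditions: KO2CN=NCO2K (excess, portionwise), AcOH, MeOH/CH2Cl2, 0 °C → rt
Reagents that add atoms: none
Why: Diimide reduction (concerted syn transfer of H2) should saturate the cis ring alkene without cleaving the O–O bond, as in the classical reduction of unsaturated endoperoxides.

Step 9
Reactants: 14 ethyl 3-[(3R,6S)-3,6-dimethyl-6-(8-phenyloctyl)-1,2-dioxan-3-yl]propanoate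
Product: 15 3-[(3R,6S)-3,6-dimethyl-6-(8-phenyloctyl)-1,2-dioxan-3-yl]propanoic acid
Conditions: LiOH·H2O, THF/H2O, 0 °C → rt; then 1 M HCl to pH 3
Reagents that add atoms: lithium hydroxide (its oxygen ends in the carboxyl group), [Li+].[OH-]
Why: Saponification of the ethyl ester should be clean because a di-tertiary dialkyl peroxide has no α-hydrogen for base-induced Kornblum–DeLaMare fragmentation.

Compound list
1 | (7-bromoheptyl)benzene | BrCCCCCCCc1ccccc1 | starting material
2 | (S)-2-methylglycidol | C[C@@]1(CO1)CO | starting material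
3 | 7-phenylheptylmagnesium bromide | Br[Mg]CCCCCCCc1ccccc1 | intermediate
4 | (R)-2-methyl-10-phenyldecane-1,2-diol | C[C@@](O)(CCCCCCCCc1ccccc1)CO | intermediate
5 | (R)-2-hydroxy-2-methyl-10-phenyldecyl 4-methylbenzenesulfonate | C[C@@](O)(CCCCCCCCc1ccccc1)COS(=O)(=O)c1ccc(C)cc1 | intermediate
6 | (R)-2-methyl-2-(8-phenyloctyl)oxirane | C[C@@]1(CCCCCCCCc2ccccc2)CO1 | intermediate
7 | (S)-2-hydroperoxy-2-methyl-10-phenyldecan-1-ol | C[C@](OO)(CCCCCCCCc1ccccc1)CO | intermediate
8 | (S)-2-methyl-10-phenyl-2-[(triethylsilyl)peroxy]decan-1-ol | C[C@](OO[Si](CC)(CC)CC)(CCCCCCCCc1ccccc1)CO | intermediate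
9 | (S)-2-methyl-10-phenyl-2-[(triethylsilyl)peroxy]decanal | C[C@](OO[Si](CC)(CC)CC)(CCCCCCCCc1ccccc1)C=O | intermediate
10 | ethyl 4-methylpent-4-enoate | C=C(C)CCC(=O)OCC | starting material
11 | ethyl 3-[(3S,6S)-3,6-dimethyl-6-(8-phenyloctyl)-5-[(triethylsilyl)oxy]-1,2-dioxan-3-yl]propanoate (C5 epimers) | C[C@]1(CCCCCCCCc2ccccc2)C(O[Si](CC)(CC)CC)C[C@](C)(CCC(=O)OCC)OO1 | intermediate
12 | ethyl 3-[(3S,6S)-5-hydroxy-3,6-dimethyl-6-(8-phenyloctyl)-1,2-dioxan-3-yl]propanoate (C5 epimers) | C[C@]1(CCCCCCCCc2ccccc2)C(O)C[C@](C)(CCC(=O)OCC)OO1 | intermediate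
13 | ethyl 3-[(3S,6S)-3,6-dimethyl-6-(8-phenyloctyl)-3,6-dihydro-1,2-dioxin-3-yl]propanoate | C[C@]1(CCCCCCCCc2ccccc2)C=C[C@](C)(CCC(=O)OCC)OO1 | intermediate
14 | ethyl 3-[(3R,6S)-3,6-dimethyl-6-(8-phenyloctyl)-1,2-dioxan-3-yl]propanoate | C[C@]1(CCCCCCCCc2ccccc2)CC[C@](C)(CCC(=O)OCC)OO1 | intermediate
15 | 3-[(3R,6S)-3,6-dimethyl-6-(8-phenyloctyl)-1,2-dioxan-3-yl]propanoic acid | C[C@]1(CCCCCCCCc2ccccc2)CC[C@](C)(CCC(=O)O)OO1 | target

Total step count: 9
Longest linear sequence: 9 steps (2 → 4 → 6 → 7 → 8 → 9 → 12 → 13 → 14 → 15)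

Steps most likely to fail

Step 6 (Proposed new method). The tertiary cation may be lost by proton elimination or capped by the ester carbonyl faster than the peroxide oxygen closes the ring. The Lewis acid may trigger O–O heterolysis with a 1,2-shift. The chiral anion may fail to discriminate the two faces at C3. The fallback uses known chemistry in separate operations, sets out from 9 and returns at 12:
- An SnCl4-promoted carbonyl-ene reaction of 9 with 10 (CH2Cl2, −78 °C) should give the homoallylic alcohol ethyl (7S)-6-hydroxy-7-methyl-4-methylidene-15-phenyl-7-[(triethylsilyl)peroxy]pentadecanoate F1.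
- Bu4NF/AcOH (THF, 0 °C) should free the hydroperoxide ethyl (7S)-7-hydroperoxy-6-hydroxy-7-methyl-4-methylidene-15-phenylpentadecanoate F2.
- Cycloperoxymercuration (Hg(OAc)2, cat. HClO4, CH2Cl2) should close the ring at the tertiary alkene carbon to give the organomercurial ethyl 3-[(6S)-3-[(acetoxymercurio)methyl]-5-hydroxy-6-methyl-6-(8-phenyloctyl)-1,2-dioxan-3-yl]propanoate F3.
- NaBH4 in aq NaOH should turn CH2HgOAc into the C3 methyl and give 12 as a mixture at C3, from which the 3S epimer would be separated by preparative HPLC.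

Step 3. The tertiary C–O bond may ionise ahead of peroxide attack, which would lose the invertive pathway and erode enantiopurity, or H2O2 may attack the CH2 terminus. The fallback replaces stereospecific substitution by enzymatic resolution, sets out from 6 and returns at 8, bypassing steps 3 and 4:
- Isomerisation of 6 with Et2Al(tmp) (benzene, 0 °C) should give mainly 2-methylidene-10-phenyldecan-1-ol F4.
- Mukaiyama–Isayama silylperoxidation (Co(acac)2, O2, Et3SiH, ClCH2CH2Cl, rt) should give racemic 2-methyl-10-phenyl-2-[(triethylsilyl)peroxy]decan-1-ol F5.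
- Kinetic resolution with a lipase (serine hydrolase, selected by screening; vinyl acetate, MTBE) should acetylate the R enantiomer to (R)-2-methyl-10-phenyl-2-[(triethylsilyl)peroxy]decyl acetate F6 and leave (S)-8, at the price of at most half of the material.

Step 7. The C5 sulfamate, next to the peroxy-bearing quaternary C6, may ionise and undergo a 1,2-shift or ring contraction in place of syn-elimination; the hindered ring alkene may then be reduced only sluggishly in step 8. The fallback deoxygenates through the ketone, sets out from 12 and returns at 14, bypassing steps 7 and 8: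
- Dess–Martin oxidation of 12 should give the ketone ethyl 3-[(3S,6S)-3,6-dimethyl-5-oxo-6-(8-phenyloctyl)-1,2-dioxan-3-yl]propanoate F7.
- TsNHNH2 (EtOH, rt) should give the tosylhydrazone ethyl 3-[(3S,6S)-3,6-dimethyl-5-[2-(4-methylbenzenesulfonyl)hydrazinylidene]-6-(8-phenyloctyl)-1,2-dioxan-3-yl]propanoate F8.
- Catecholborane (CHCl3, 0 °C) followed by NaOAc·3H2O (reflux) should reduce the hydrazone carbon to CH2 and give 14 directly.

Further compounds
F1 | step 6 | ethyl (7S)-6-hydroxy-7-methyl-4-methylidene-15-phenyl-7-[(triethylsilyl)peroxy]pentadecanoate | C[C@](OO[Si](CC)(CC)CC)(CCCCCCCCc1ccccc1)C(O)CC(=C)CCC(=O)OCC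
F2 | step 6 | ethyl (7S)-7-hydroperoxy-6-hydroxy-7-methyl-4-methylidene-15-phenylpentadecanoate | C[C@](OO)(CCCCCCCCc1ccccc1)C(O)CC(=C)CCC(=O)OCC
F3 | step 6 | ethyl 3-[(6S)-3-[(acetoxymercurio)methyl]-5-hydroxy-6-methyl-6-(8-phenyloctyl)-1,2-dioxan-3-yl]propanoate | C[C@]1(CCCCCCCCc2ccccc2)C(O)CC(C[Hg]OC(C)=O)(CCC(=O)OCC)OO1
F4 | step 3 | 2-methylidene-10-phenyldecan-1-ol | C=C(CO)CCCCCCCCc1ccccc1
F5 | step 3 | rac-2-methyl-10-phenyl-2-[(triethylsilyl)peroxy]decan-1-ol | CC(OO[Si](CC)(CC)CC)(CCCCCCCCc1ccccc1)CO
F6 | step 3 | (R)-2-methyl-10-phenyl-2-[(triethylsilyl)peroxy]decyl acetate | C[C@@](OO[Si](CC)(CC)CC)(CCCCCCCCc1ccccc1)COC(C)=O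
F7 | step 7 | ethyl 3-[(3S,6S)-3,6-dimethyl-5-oxo-6-(8-phenyloctyl)-1,2-dioxan-3-yl]propanoate | C[C@]1(CCCCCCCCc2ccccc2)C(=O)C[C@](C)(CCC(=O)OCC)OO1
F8 | step 7 | ethyl 3-[(3S,6S)-3,6-dimethyl-5-[2-(4-methylbenzenesulfonyl)hydrazinylidene]-6-(8-phenyloctyl)-1,2-dioxan-3-yl]propanoate | C[C@]1(CCCCCCCCc2ccccc2)C(=NNS(=O)(=O)c2ccc(C)cc2)C[C@](C)(CCC(=O)OCC)OO1
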